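The route rests on cutting the one benzene ring into three pieces: an isopropenyl alkoxycarbene chromium complex (ring carbons C4–C5–C6, with the C4 oxygen and the C5 methyl), one CO ligand (C1 and its oxygen) and a terminal enyne (C2–C3, carrying the benzoyloxymethyl-vinyl group). A Dötz benzannulation forms the three ring C–C bonds in one operation and exploits the ring's defining feature: two para oxygens in different states, the one on C1 beside the alkenyl-bearing C2, the one on C4 beside the methyl-bearing C5, with C3 and C6 as CH. The precursors are the 4-methoxybenzyloxy (PMB-oxy) isopropenyl carbene pentacarbonylchromium complex and 2-methylenebut-3-yn-1-yl benzoate; acylation and PMB removal finish the route.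

Key step: step 6

Remark: the target has no stereocentre and no stereogenic double bond, so it is achiral and no enantiomer has to be chosen; ring numbering used here is C1 (O-isobutyrate), C2 (alkenyl), C3 (H), C4 (OH), C5 (CH3), C6 (H).

Step 1
Reactants: 1 2-bromopropene; 2 chromium hexacarbonyl
Product: 5 tetramethylammonium pentacarbonyl(2-methyl-1-oxidoprop-2-en-1-ylidene)chromate, via 2-propenyllithium 3 (not isolated), via lithium acylchromate 4 (not isolated)
Conditions: t-BuLi (2.0 equiv), Et2O, −78 °C; then Cr(CO)6, Et2O, 0 °C → rt; then Me4NBr, degassed H2O, 0 °C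
Reagents that add atoms: tetramethylammonium bromide C[N+](C)(C)C.[Br-]; tert-butyllithium [Li]C(C)(C)C (its lithium stays only in 3 and 4)
Why: Bromine–lithium exchange gives the vinyllithium, which adds to a CO ligand of Cr(CO)6 in the classical Fischer acylmetalate synthesis, and cation metathesis gives the easily handled, CH2Cl2-soluble ammonium salt.

Step 2
Reactants: 5 tetramethylammonium pentacarbonyl(2-methyl-1-oxidoprop-2-en-1-ylidene)chromate
Product: 7 pentacarbonyl[(4-methoxybenzyloxy)(prop-1-en-2-yl)carbene]chromium, via pivaloyloxycarbene complex 6 (not isolated)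
Conditions: t-BuCOCl (1.05 equiv), CH2Cl2, −40 °C; then 4-methoxybenzyl alcohol (1.2 equiv), −40 °C → rt; chromatography under Ar
Reagents that add atoms: 4-methoxybenzyl alcohol COc1ccc(CO)cc1; pivaloyl chloride CC(C)(C)C(=O)Cl (its acyl group stays only in 6)
Why: O-acylation of the acylmetalate gives an electrophilic acyloxycarbene whose carboxylate is displaced at the carbene carbon by the primary alcohol (addition–elimination, the standard entry to alkoxycarbene complexes that Meerwein salts cannot deliver), and the hindered pivaloyl group disfavours acyl transfer to the alcohol.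

Step 3
Reactants: 8 2-bromoallyl alcohol (2-bromoprop-2-en-1-ol); 9 trimethylsilylacetylene
Product: 10 2-methylene-4-(trimethylsilyl)but-3-yn-1-ol
Conditions: PdCl2(PPh3)2 (2 mol %), CuI (4 mol %), Et3N, THF, rt
Reagents that add atoms: none
Why: Sonogashira coupling of a vinyl bromide with a terminal alkyne tolerates the free allylic alcohol and builds the enyne carbon chain in one step.

Step 4
Reactants: 10 2-methylene-4-(trimethylsilyl)but-3-yn-1-ol
Product: 11 2-methylene-4-(trimethylsilyl)but-3-yn-1-yl benzoate
Conditions: BzCl, Et3N, DMAP (cat.), CH2Cl2, 0 °C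
Reagents that add atoms: benzoyl chloride O=C(Cl)c1ccccc1
Why: DMAP-catalysed acylation of a primary alcohol is routine, and doing it before desilylation means the small, volatile, water-soluble free enynol never has to be isolated.

Step 5
Reactants: 11 2-methylene-4-(trimethylsilyl)but-3-yn-1-yl benzoate
Product: 12 2-methylenebut-3-yn-1-yl benzoate
Conditions: TBAF (1.1 equiv), AcOH (1.2 equiv), THF, 0 °C; used freshly
Reagents that add atoms: none
Why: Fluoride-induced protodesilylation of an alkynylsilane is fast, and buffering with acetic acid keeps the medium non-basic so the allylic benzoate is not cleaved.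

Step 6
Reactants: 7 pentacarbonyl[(4-methoxybenzyloxy)(prop-1-en-2-yl)carbene]chromium; 12 2-methylenebut-3-yn-1-yl benzoate
Product: 14 2-[3-(benzoyloxy)prop-1-en-2-yl]-4-(4-methoxybenzyloxy)-5-methylphenol, via tricarbonylchromium arene complex 13 (not isolated)
Conditions: 12 (1.5 equiv), degassed THF (0.05 M), 50 °C, Ar; then air, daylight, EtOAc, rt; filtration through Celite
Reagents that add atoms: none
Why: Loss of a cis CO from 7 lets the alkyne bind and insert into the Cr=C bond to give an η3-vinylcarbene, CO insertion gives a chromium-bound dienylketene, and ring closure with enolisation gives the phenol as its Cr(CO)3 complex, which air and light release without oxidising the hydroquinone monoether. This is the Dötz [3+2+1] benzannulation of an alkenyl alkoxycarbene with a terminal alkyne, the substrate pairing for which phenol formation is most dependable, and conjugated enynes are established alkyne partners. The benzene ring is closed by 6π-electrocyclisation of the dienylketene, which joins the CO-derived carbon to the isopropenyl CH2 carbon after the carbene-carbon/alkyne-CH and alkyne-internal-carbon/CO bonds have formed at the metal. No stereocentre is created. The step needs regioselective insertion, secured by the steric difference between H and the alkenyl group on the alkyne, which places the substituted carbon beside the CO-derived phenol carbon. It also needs the phenol channel to outrun furan, cyclobutenone and cyclopentannulation channels, which chromium, an alkenyl carbene and THF at moderate dilution favour, while the alkene of 12 is cross-conjugated to the ketene and cannot enter the electrocyclisation.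

Step 7
Reactants: 14 2-[3-(benzoyloxy)prop-1-en-2-yl]-4-(4-methoxybenzyloxy)-5-methylphenol
Product: 15 2-[5-(4-methoxybenzyloxy)-4-methyl-2-(2-methylpropanoyloxy)phenyl]prop-2-en-1-yl benzoate
Conditions: i-PrCOCl (1.2 equiv), Et3N, DMAP (cat.), CH2Cl2, 0 °C; run directly on freshly isolated 14
Reagents that add atoms: isobutyryl chloride CC(C)C(=O)Cl
Why: Acylation of the only free hydroxyl, the CO-derived phenol, is unambiguous and also removes the air sensitivity of the hydroquinone monoether.

Step 8
Reactants: 15 2-[5-(4-methoxybenzyloxy)-4-methyl-2-(2-methylpropanoyloxy)phenyl]prop-2-en-1-yl benzoate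
Product: 16 2-[5-hydroxy-4-methyl-2-(2-methylpropanoyloxy)phenyl]prop-2-en-1-yl benzoate (CNP0245407.0)
Conditions: DDQ (1.2 equiv), CH2Cl2/pH 7 phosphate buffer (10:1), 0 °C → rt
Reagents that add atoms: none
Why: Oxidative PMB cleavage (hydride abstraction at the PMB benzylic carbon, then hydrolysis of the oxocarbenium ion to the phenol and anisaldehyde) runs under neutral conditions that leave both esters and the electron-poor 1,1-disubstituted alkene untouched.

Compound list
1 | 2-bromopropene | C=C(C)Br | starting material
2 | chromium hexacarbonyl | O=C=[Cr](=C=O)(=C=O)(=C=O)(=C=O)=C=O | starting material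
3 | 2-propenyllithium (prop-1-en-2-yllithium) | [Li]C(C)=C | intermediate
4 | lithium pentacarbonyl(2-methyl-1-oxidoprop-2-en-1-ylidene)chromate | C=C(C)C([O-])=[Cr](=C=O)(=C=O)(=C=O)(=C=O)=C=O.[Li+] | intermediate
5 | tetramethylammonium pentacarbonyl(2-methyl-1-oxidoprop-2-en-1-ylidene)chromate | C=C(C)C([O-])=[Cr](=C=O)(=C=O)(=C=O)(=C=O)=C=O.C[N+](C)(C)C | intermediate
6 | pentacarbonyl[(pivaloyloxy)(prop-1-en-2-yl)carbene]chromium | C=C(C)C(OC(=O)C(C)(C)C)=[Cr](=C=O)(=C=O)(=C=O)(=C=O)=C=O | intermediate
7 | pentacarbonyl[(4-methoxybenzyloxy)(prop-1-en-2-yl)carbene]chromium | C=C(C)C(OCc1ccc(OC)cc1)=[Cr](=C=O)(=C=O)(=C=O)(=C=O)=C=O | intermediate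
8 | 2-bromoallyl alcohol (2-bromoprop-2-en-1-ol) | C=C(Br)CO | starting material
9 | trimethylsilylacetylene | C#C[Si](C)(C)C | starting material
10 | 2-methylene-4-(trimethylsilyl)but-3-yn-1-ol | C=C(CO)C#C[Si](C)(C)C | intermediate
11 | 2-methylene-4-(trimethylsilyl)but-3-yn-1-yl benzoate | C=C(COC(=O)c1ccccc1)C#C[Si](C)(C)C | intermediate
12 | 2-methylenebut-3-yn-1-yl benzoate | C#CC(=C)COC(=O)c1ccccc1 | intermediate
13 | tricarbonyl(η6-arene)chromium complex of phenol 14 (written as arene plus Cr(CO)3 fragment) | C=C(COC(=O)c1ccccc1)c1cc(OCc2ccc(OC)cc2)c(C)cc1O.O=C=[Cr](=C=O)=C=O | intermediate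
14 | 2-[3-(benzoyloxy)prop-1-en-2-yl]-4-(4-methoxybenzyloxy)-5-methylphenol | C=C(COC(=O)c1ccccc1)c1cc(OCc2ccc(OC)cc2)c(C)cc1O | intermediate
15 | 2-[5-(4-methoxybenzyloxy)-4-methyl-2-(2-methylpropanoyloxy)phenyl]prop-2-en-1-yl benzoate | C=C(COC(=O)c1ccccc1)c1cc(OCc2ccc(OC)cc2)c(C)cc1OC(=O)C(C)C | intermediate
16 | 2-[5-hydroxy-4-methyl-2-(2-methylpropanoyloxy)phenyl]prop-2-en-1-yl benzoate | C=C(COC(=O)c1ccccc1)c1cc(O)c(C)cc1OC(=O)C(C)C | target

Total step count: 8. Longest linear sequence: 6 steps (steps 3, 4, 5, 6, 7, 8, from 2-bromoallyl alcohol); the carbene branch (steps 1, 2) joins at step 6.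

Steps most likely to fail, riskiest first:

Step 6. The vinylcarbene intermediate may be diverted before CO insertion and electrocyclisation (furan, cyclobutenone or cyclopentannulation channels, or metal-mediated oligomerisation of the functionalised enyne), possibly aggravated by ionisation of the allylic benzoate at low-valent chromium. The fallback sets out from 7 and returns at 15; it keeps the ester out of the alkyne and introduces the allylic oxygen after the ring exists. Carbene 7 and commercial 2-methylbut-1-en-3-yne, under the conditions of step 6, should give 4-(4-methoxybenzyloxy)-5-methyl-2-(prop-1-en-2-yl)phenol F1. Isobutyryl chloride/Et3N/DMAP should then give 4-(4-methoxybenzyloxy)-5-methyl-2-(prop-1-en-2-yl)phenyl 2-methylpropanoate F2. Catalytic SeO2 with t-BuOOH in CH2Cl2 should hydroxylate the single allylic methyl group (ene reaction, then [2,3]-shift) to give 2-(3-hydroxyprop-1-en-2-yl)-4-(4-methoxybenzyloxy)-5-methylphenyl 2-methylpropanoate F3. Benzoylation (BzCl, pyridine, 0 °C, kept cold and short to avoid isobutyryl migration) rejoins the route at 15.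

Step 2. The alcohol may be acylated by the acyloxycarbene instead of substituting at the carbene carbon, which returns the acylmetalate, or it may add in conjugate fashion to the electrophilic isopropenyl terminus. The fallback sets out from 5 and returns at 16; it avoids alcohol exchange altogether. Alkylation of 5 with trimethyloxonium tetrafluoroborate (CH2Cl2, 0 °C) should give the well-behaved pentacarbonyl[methoxy(prop-1-en-2-yl)carbene]chromium F4. Benzannulation of F4 with 12 as in step 6 should give 2-(2-hydroxy-5-methoxy-4-methylphenyl)prop-2-en-1-yl benzoate F5, and isobutyrylation as in step 7 should give 2-[5-methoxy-4-methyl-2-(2-methylpropanoyloxy)phenyl]prop-2-en-1-yl benzoate F6. Aryl methyl ether cleavage with BCl3/n-Bu4NI (CH2Cl2, −78 → 0 °C) should then give 16. This trades an easier carbene synthesis for a harder final deprotection in the presence of the allylic benzoate.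

Step 8. Hydride abstraction from an aryl (rather than alkyl) PMB ether may be sluggish, and the liberated phenol may be over-oxidised by the quinone. The fallback sets out from 15 and returns at 16 and makes no new compound (F0). It replaces the oxidative cleavage by non-oxidative acidolysis: TFA (5–10 % v/v) in CH2Cl2 at 0 °C with pentamethylbenzene (3 equiv) as cation trap should ionise the aryl PMB ether within minutes, the scavenger intercepting the 4-methoxybenzyl cation before it can alkylate the product ring.

Further compounds
F1 | step 6 | 4-(4-methoxybenzyloxy)-5-methyl-2-(prop-1-en-2-yl)phenol | C=C(C)c1cc(OCc2ccc(OC)cc2)c(C)cc1O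
F2 | step 6 | 4-(4-methoxybenzyloxy)-5-methyl-2-(prop-1-en-2-yl)phenyl 2-methylpropanoate | C=C(C)c1cc(OCc2ccc(OC)cc2)c(C)cc1OC(=O)C(C)C
F3 | step 6 | 2-(3-hydroxyprop-1-en-2-yl)-4-(4-methoxybenzyloxy)-5-methylphenyl 2-methylpropanoate | C=C(CO)c1cc(OCc2ccc(OC)cc2)c(C)cc1OC(=O)C(C)C
F4 | step 2 | pentacarbonyl[methoxy(prop-1-en-2-yl)carbene]chromium | C=C(C)C(OC)=[Cr](=C=O)(=C=O)(=C=O)(=C=O)=C=O
F5 | step 2 | 2-(2-hydroxy-5-methoxy-4-methylphenyl)prop-2-en-1-yl benzoate | C=C(COC(=O)c1ccccc1)c1cc(OC)c(C)cc1O
F6 | step 2 | 2-[5-methoxy-4-methyl-2-(2-methylpropanoyloxy)phenyl]prop-2-en-1-yl benzoate | C=C(COC(=O)c1ccccc1)c1cc(OC)c(C)cc1OC(=O)C(C)C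
F0 | step 8 | none | none
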